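## Plan

- **Cuts (retrosynthetic order):** the acetyl–O bond at C4; then, together, ring bond C3–C4 and the C5–O bond, which unfolds the cyclopentenone into an (S)-3-(1-acetoxypentadecyl)-4-pyranone; then acetyl–O and C–H at C1′ (back to a ketone); then the pyranone O–C bonds and C4–C5 (one carbon from an amide acetal); last C5–C1′ (acid chloride plus a four-carbon enaminone).
- **Enabling feature:** ring carbons C1–C5 of the cyclopentenone (C1 ketone, C2=C3, C4–O, C5–O) are the five carbons of a 3-substituted 4-pyranone whose ring oxygen ends on C4. The carbonyl oxygen of the C1′ acetate sits where a five-membered ring can deliver it to C5.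
- **Forward order:** the C15 chain is joined to the enaminone by C-acylation, the pyranone ring is closed, the ketone is reduced and acetylated, light contracts the six-membered heterocycle to the five-membered carbocycle, and the C4 hydroxyl is acetylated.
- **Stereochemistry:** C1′ comes from a catalyst-controlled ketone reduction. C4 and C5 arise together in the ring contraction: trans to each other through capture anti to the oxirane, and of the right sense relative to C1′ through allylic strain.

Key step: step 5

Remark: target numbering is used throughout (C1 ketone, C2=C3, C4 acetoxy carbon, C5 tertiary carbinol, C1′ acetoxy carbon of the side chain); the three starting materials are taken as purchasable.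

## Route

Step 1
Reactants: 1 (E)-4-(dimethylamino)but-3-en-2-one; 2 pentadecanoyl chloride
Product: 3 (E)-1-(dimethylamino)nonadec-1-ene-3,5-dione
Conditions: 1 (2.1 equiv), LiN(SiMe3)2 (2.1 equiv), THF, −78 °C; 2 (1.0 equiv), −78 → −30 °C; AcOH (1.1 equiv), pH 7 buffer work-up, used crude
Reagents that add atoms: none
Why: Claisen-type C-acylation of a ketone lithium enolate: the vinylogous amide 1 can be deprotonated only at its methyl group, the cross-conjugated enolate attacks the acid chloride to form the C5–C1′ bond, and the second equivalent of enolate takes up the acidic β-diketone proton, the work-up staying neutral because acid would close 3 to a 2-alkylpyranone.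

Step 2
Reactants: 3 (E)-1-(dimethylamino)nonadec-1-ene-3,5-dione; 4 N,N-dimethylformamide dimethyl acetal
Product: 6 3-pentadecanoyl-4H-pyran-4-one, via bis-enaminone 5 (not isolated)
Conditions: 4 (1.3 equiv), toluene, 20 → 50 °C; concentrate; 2 M aq HCl, THF, 0 → 20 °C
Reagents that add atoms: water, O
Why: Aminomethylenation (enamine condensation) at the only doubly activated methylene of 3 followed by acid-induced pyranone cyclisation, in which the more basic mono-acyl enaminone arm should be hydrolysed first to its formyl enol, whose oxygen displaces dimethylamine from the central aminomethylene carbon by addition–elimination, the closure mode known for aminomethylene β-dicarbonyl compounds carrying an enolised β-ketoaldehyde arm.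

Step 3
Reactants: 6 3-pentadecanoyl-4H-pyran-4-one
Product: 7 3-[(1S)-1-hydroxypentadecyl]-4H-pyran-4-one
Conditions: (R)-1-methyl-3,3-diphenyltetrahydro-1H,3H-pyrrolo[1,2-c][1,3,2]oxazaborole (the (R)-methyl CBS catalyst, 0.2 equiv), catecholborane (1.5 equiv), toluene/CH2Cl2, −78 °C; MeOH quench, pH 7 work-up
Reagents that add atoms: none
Why: Corey–Bakshi–Shibata reduction, in which the exocyclic ketone is the only reactive carbonyl (the ring carbonyl is a doubly vinylogous ester) and, with the planar pyranonyl group as the large and the n-tetradecyl chain as the small substituent, the (R)-catalyst should deliver hydride to the face that gives the (S)-carbinol, which sets C1′.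

Step 4
Reactants: 7 3-[(1S)-1-hydroxypentadecyl]-4H-pyran-4-one
Product: 8 (1S)-1-(4-oxo-4H-pyran-3-yl)pentadecyl acetate
Conditions: Ac2O (1.5 equiv), pyridine, CH2Cl2, 0 → 20 °C
Reagents that add atoms: acetic anhydride, CC(=O)OC(C)=O
Why: Acylation of a secondary alcohol with acetic anhydride and pyridine, which breaks no bond at C1′ and so keeps its configuration, 4-(dimethylamino)pyridine being left out to avoid SN2′ attack on the allylic acetate.

Step 5
Reactants: 8 (1S)-1-(4-oxo-4H-pyran-3-yl)pentadecyl acetate
Product: 11 (1S)-1-[(1R,5R)-1,5-dihydroxy-2-oxocyclopent-3-en-1-yl]pentadecyl acetate, via oxirane-fused oxyallyl zwitterion 9 (not isolated), via spiro acetoxonium alkoxide 10 (not isolated)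
Conditions: hν 254 nm (low-pressure Hg lamps, quartz), 3 mM in (CF3)2CHOH/H2O 50:1, N2-sparged, 15 °C, stopped near full conversion; solid NaHCO3, concentrate, chromatography
Reagents that add atoms: water, O
Why: Proposed new method: excitation of the cross-conjugated pyranone should cause disrotatory 4π-electrocyclisation between the two oxygen-bearing ring carbons (C3–C4 of 12), closing the five-membered carbocycle as zwitterion 9; the acetate carbonyl oxygen then adds to the substituted terminus C5 through a five-membered ring (5-exo closure, classical neighbouring-group participation), the enolate expels the oxirane oxygen by β-elimination to unveil the C2=C3 enone and the C4 oxygen (10), and water opens the acetoxonium at its central carbon, the more acidic tertiary α-ketol oxygen leaving so that the acetate stays on C1′. The closest known reaction type is the photochemical ring contraction of 4-pyranones in hydroxylic media, where water, alcohols or tethered hydroxyl and carboxyl groups capture the same zwitterion to give trans-4,5-dioxygenated cyclopent-2-enones; capture by an ester carbonyl is the untested element. C4 is set by the oxirane, since capture anti to it makes C4–O and C5–O trans. C5 is set by C1′: allylic 1,3-strain keeps the C1′–H in the ring plane beside the enolate oxygen, so the acetate reaches the face anti to the oxirane only in the zwitterion whose oxirane lies on the side of the tetradecyl chain, while the other, reversibly formed zwitterion should return to 8. The step needs oxygen delivery to C5 and not to the unsubstituted terminus C2; the five-membered tether of the C1′ acetate secures this, helped by the weakly nucleophilic, strongly ionising solvent.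

Step 6
Reactants: 11 (1S)-1-[(1R,5R)-1,5-dihydroxy-2-oxocyclopent-3-en-1-yl]pentadecyl acetate
Product: 12 (1S)-1-[(1S,5R)-5-acetoxy-1-hydroxy-2-oxocyclopent-3-en-1-yl]pentadecyl acetate (CNP0259741.2)
Conditions: Ac2O (1.3 equiv), pyridine, CH2Cl2, 0 °C
Reagents that add atoms: acetic anhydride, CC(=O)OC(C)=O
Why: Selective acylation, in which the secondary allylic C4 hydroxyl reacts with acetic anhydride and pyridine at 0 °C while the hindered tertiary C5 hydroxyl, flanked by the ketone and C1′, should stay free in the absence of a stronger acyl-transfer catalyst, and no stereocentre is touched.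

## Compound list

1 | (E)-4-(dimethylamino)but-3-en-2-one | CC(=O)/C=C/N(C)C | starting material
2 | pentadecanoyl chloride | CCCCCCCCCCCCCCC(Cl)=O | starting material
3 | (E)-1-(dimethylamino)nonadec-1-ene-3,5-dione | CCCCCCCCCCCCCCC(=O)CC(=O)/C=C/N(C)C | intermediate
4 | N,N-dimethylformamide dimethyl acetal | COC(OC)N(C)C | starting material
5 | (1E)-1-(dimethylamino)-4-[(dimethylamino)methylidene]nonadec-1-ene-3,5-dione (bis-enaminone, not isolated) | CCCCCCCCCCCCCCC(=O)C(=CN(C)C)C(=O)/C=C/N(C)C | intermediate
6 | 3-pentadecanoyl-4H-pyran-4-one | CCCCCCCCCCCCCCC(=O)C1=COC=CC1=O | intermediate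
7 | 3-[(1S)-1-hydroxypentadecyl]-4H-pyran-4-one | CCCCCCCCCCCCCC[C@H](O)C1=COC=CC1=O | intermediate
8 | (1S)-1-(4-oxo-4H-pyran-3-yl)pentadecyl acetate | CCCCCCCCCCCCCC[C@H](OC(C)=O)C1=COC=CC1=O | intermediate
9 | 2-[(1S)-1-acetoxypentadecyl]-6-oxabicyclo[3.1.0]hex-3-en-2-ylium-3-olate (oxyallyl zwitterion, oxirane cis-fused on the face of the later C4–O; not isolated) | CCCCCCCCCCCCCC[C@H](OC(C)=O)[C+]1C([O-])=C[C@H]2O[C@@H]12 | intermediate
10 | 2-methyl-6-oxo-4-tetradecyl-1,3-dioxaspiro[4.4]non-7-en-2-ylium-9-olate (acetoxonium spiro at C5, C4 alkoxide, configuration as in 11; not isolated) | CCCCCCCCCCCCCC[C@@H]1OC(C)=[O+][C@@]12C(=O)C=C[C@H]2[O-] | intermediate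
11 | (1S)-1-[(1R,5R)-1,5-dihydroxy-2-oxocyclopent-3-en-1-yl]pentadecyl acetate (4,5-trans diol, same spatial arrangement as 12) | CCCCCCCCCCCCCC[C@H](OC(C)=O)[C@@]1(O)C(=O)C=C[C@H]1O | intermediate
12 | (1S)-1-[(1S,5R)-5-acetoxy-1-hydroxy-2-oxocyclopent-3-en-1-yl]pentadecyl acetate, i.e. (4R,5S)-4-acetoxy-5-[(1S)-1-acetoxypentadecyl]-5-hydroxycyclopent-2-en-1-one | CCCCCCCCCCCCCC[C@H](OC(C)=O)[C@@]1(O)C(=O)C=C[C@H]1OC(C)=O | target

Total step count: 6
Longest linear sequence: 6 steps (1 or 2 → 12)

## Steps most likely to fail

**Step 5 (proposed new method).**
- What may go wrong: the acetate carbonyl may be too weak a nucleophile, so that the zwitterion reverts, rearranges to a 2-pyranone or is captured by solvent at the unsubstituted terminus. The two faces may be poorly discriminated, the enone product may be photolysed further, and the acetoxonium may open toward the tertiary acetate.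
- Fallback (known solvent capture by water in place of internal acetate capture): setting out from 7, irradiation at 254 nm in dilute MeCN/H2O should give photohydration to trans-4,5-dihydroxycyclopent-2-enones. After chromatographic removal of the regioisomer from capture at the unsubstituted terminus and of the diastereomer with both ring centres inverted, this would leave (4R,5S)-4,5-dihydroxy-5-[(1S)-1-hydroxypentadecyl]cyclopent-2-en-1-one F1. Acetylation of its two secondary hydroxyls (Ac2O 2.5 equiv, pyridine, 0 → 20 °C) comes back to the route at 12.

**Step 2.**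
- What may go wrong: ring closure through the pentadecanoyl carbonyl oxygen instead of the formyl enol oxygen, or hydrolytic opening of the electrophilic acylpyranone during the acid stage.
- Fallback (side chain carried at the alcohol oxidation level, so that no second carbonyl can compete): setting out from 1, its lithium enolate (LiN(SiMe3)2, THF, −78 °C) would add to pentadecanal to give racemic (E)-1-(dimethylamino)-5-hydroxynonadec-1-en-3-one F2. Silylation (tert-butyldimethylsilyl chloride, imidazole, DMF) gives (E)-5-[(tert-butyldimethylsilyl)oxy]-1-(dimethylamino)nonadec-1-en-3-one F3. Kinetic enolisation at C4 (LiN(SiMe3)2, −78 °C) and formylation with 2,2,2-trifluoroethyl formate would give (1E)-5-[(tert-butyldimethylsilyl)oxy]-1-(dimethylamino)-4-(hydroxymethylidene)nonadec-1-en-3-one F4, not isolated. CF3CO2H in CH2Cl2 closes it through its only enol oxygen to 3-{1-[(tert-butyldimethylsilyl)oxy]pentadecyl}-4H-pyran-4-one F5. HF·pyridine in THF frees racemic 3-(1-hydroxypentadecyl)-4H-pyran-4-one F6, and Dess–Martin oxidation comes back to the route at 6.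

**Step 3.**
- What may go wrong: conjugate hydride delivery to the doubly activated ring carbon next to the acyl group, or reduction outside the catalyst by borane held on the basic ring carbonyl, either of which lowers chemical yield or enantiomeric purity.
- Fallback (kinetic resolution in place of asymmetric reduction): setting out from 6, Luche reduction (NaBH4, CeCl3·7H2O, MeOH, −78 °C) gives racemic 3-(1-hydroxypentadecyl)-4H-pyran-4-one F6. Lipase from Burkholderia cepacia with vinyl acetate in tert-butyl methyl ether should acetylate the (R)-alcohol faster (Kazlauskas rule), giving (1R)-1-(4-oxo-4H-pyran-3-yl)pentadecyl acetate F7. The unreacted (S)-alcohol is 7, where the route is rejoined after chromatography.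

## Further compounds

F1 | step 5 | (4R,5S)-4,5-dihydroxy-5-[(1S)-1-hydroxypentadecyl]cyclopent-2-en-1-one | CCCCCCCCCCCCCC[C@H](O)[C@@]1(O)C(=O)C=C[C@H]1O
F2 | step 2 | (E)-1-(dimethylamino)-5-hydroxynonadec-1-en-3-one (racemic) | CCCCCCCCCCCCCCC(O)CC(=O)/C=C/N(C)C
F3 | step 2 | (E)-5-[(tert-butyldimethylsilyl)oxy]-1-(dimethylamino)nonadec-1-en-3-one (racemic) | CCCCCCCCCCCCCCC(O[Si](C)(C)C(C)(C)C)CC(=O)/C=C/N(C)C
F4 | step 2 | (1E)-5-[(tert-butyldimethylsilyl)oxy]-1-(dimethylamino)-4-(hydroxymethylidene)nonadec-1-en-3-one (racemic, not isolated) | CCCCCCCCCCCCCCC(O[Si](C)(C)C(C)(C)C)C(=CO)C(=O)/C=C/N(C)C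
F5 | step 2 | 3-{1-[(tert-butyldimethylsilyl)oxy]pentadecyl}-4H-pyran-4-one (racemic) | CCCCCCCCCCCCCCC(O[Si](C)(C)C(C)(C)C)C1=COC=CC1=O
F6 | step 2 | 3-(1-hydroxypentadecyl)-4H-pyran-4-one (racemic) | CCCCCCCCCCCCCCC(O)C1=COC=CC1=O
F7 | step 3 | (1R)-1-(4-oxo-4H-pyran-3-yl)pentadecyl acetate | CCCCCCCCCCCCCC[C@@H](OC(C)=O)C1=COC=CC1=O
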